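At 5.00 min the cedar run still holds 82.8% of its starting material. The missing 17.2% stands against 16.2% of target, a gap of 1 percentage point with a scatter of 1 point on each reading, so I read target and reacted part as one number.

| flask | starting material | reagent in the second phase | remark | time | volume of the second phase over the first |
|---|---|---|---|---|---|
| ash | 21 mM | 0.90 equiv | run made earlier |  |  |
| birch | 32 mM | 0.90 equiv | run made earlier |  |  |
| cedar | 42 mM | 1.4 equiv | run made earlier |  |  |
| flask | 42 mM | 0.900 equiv |  | 8.0 min | 0.25 |

| run | time / min | target / % | starting material / % |
|---|---|---|---|
| ash | 0.833 | 0.7 | 99.5 |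
| ash | 1.50 | 1.3 | 100.2 |
| ash | 2.50 | 5.0 | 96.1 |
| ash | 3.00 | 1.9 | 96.1 |
| ash | 4.00 | 3.9 | 95.7 |
| ash | 5.00 | 6.5 | 93.9 |
| birch | 0.417 | 0 | 98.8 |
| birch | 0.667 | 0.2 | 99.0 |
| birch | 1.00 | 2.1 | 98.2 |
| birch | 2.00 | 2.9 | 95.5 |
| birch | 3.00 | 5.6 | 92.6 |
| birch | 5.00 | 9.8 | 89.5 |
| cedar | 0.417 | 0.8 | 98.4 |
| cedar | 0.667 | 2.2 | 97.7 |
| cedar | 1.33 | 5.0 | 94.6 |
| cedar | 2.50 | 10.9 | 90.9 |
| cedar | 5.00 | 16.2 | 82.8 |

(each reading ± 1 percentage point)

- in the second phase: reagent in the second phase; everything else is in the first
- charges count per volume of the first phase; a concentration in a rate is the amount of a species over the volume of its own phase; every rate counts per litre of the first phase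
- the earlier runs hold the two phases in the same ratio of volumes as the flask asked about

- how much target there is at 8.0 min, in percent of the starting material charged
- part of the starting material charged that has reacted at 8.0 min

What does that percentage follow? From ash to birch, at equal equivalents, c(reagent in the second phase), charged per volume of the first phase, rises by a factor of 1.52, and target at 5.00 min by 1.51. So I divide by that concentration. Target, as a fraction of the starting material charged, per minute and per mM of that charge, reads 6.88 × 10⁻⁴ /mM/min in ash, 6.81 × 10⁻⁴ /mM/min in birch and 5.51 × 10⁻⁴ /mM/min in cedar, which is lower. I call this specific rate g; it belongs to the ratio of volumes that these runs share with the flask, and it treats the loss of starting material as pseudo-first-order.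

Which g suits the flask? I take cedar's, whose target reading is larger and whose starting material equals the flask's. The flask's charge of reagent in the second phase, 37.8 mM per volume of the first phase, then gives me 16.7% of target over 8.0 min.

The forecast gives 15.5% of target and 16.3% reacted, holding that “the rate is roughly first order in both starting material and reagent”; my figure stands above its target.

The flask gives 17.4% of target and 17.4% reacted.

    reagent in the reaction phase ⇌ reagent in the second phase, rate k1*([reagent in the reaction phase] - [reagent in the second phase]/K1) per volume of the first phase (partition coefficient = 76.0, kL = 0.0930 /s)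
    reagent in the reaction phase → decomposed reagent (k = 0.00950 /s)
    starting material + reagent in the reaction phase → target (k = 0.320 /M/s)

Over its 8.0 min the flask's own g comes to 5.76 × 10⁻⁴ /mM/min. At 8.00 min reagent in the reaction phase goes to target 1.2 times as fast as to decomposed reagent, and c(reagent in the reaction phase) in the flask has moved from 1.48 mM at 0.800 min to 1.03 mM at 8.00 min.

For the same flask read at 2.0 min, cedar's g gives 4.17%, and the computed target is higher, at 5.11%, with c(reagent in the reaction phase) at 1.40 mM.

The data are calculated from invented constants; noise was put on by code.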